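**Strategy.** Ring A is cut across C2–C3 and C4–C5. One catalytic enantioselective Diels–Alder reaction of methacrolein with an (E)-diene then builds the cyclohexene together with its two adjacent stereocentres: quaternary C4 (bearing the C18 methyl and the C19 carbonyl carbon) and tertiary C5 (bearing H and C6), with C19 and C6 on the same face. The diene is the silyl ether of (E)-4-methylhexa-3,5-dien-1-ol; its inner methyl is C20 and its oxygenated arm is C6–C7. The surviving C1=C10 alkene is used, through a C2 carbinol, to carry C9 onto C10 by a [3,3] shift. Ring B is closed at C7–C8 as an 8-ketone, which fixes C9 and later takes C17.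

Key step: step 5

**Remarks on the chemistry**
- Locants C1–C20 follow labdane numbering; α is the face of H-5, β the face of C-20.
- Assumption: on the accepted model for 2-substituted acroleins (formyl C–H···O contact, s-trans enal lying over the near phenyl group), the catalyst made from (S)-α,α-diphenylprolinol should expose the Cα-Re face of methacrolein, which is the face required. If the sense proves opposite, the (R)-catalyst is used and nothing else changes.
- The diene is kept as the tert-butyldimethylsilyl ether: it tolerates the boron Lewis acid at −78 °C and is later the only group removed by fluoride.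
- C19 is carried as a dioxolane from step 6 to step 24, so that no electrophilic carbonyl lies within reach of C7 during the carbanion steps.
- C9 is carried as an epimer mixture from step 15 to step 20 and is set in step 21.

**Route**

Step 1
Reactants: 1 propane-1,3-diol
Product: 2 3-[(tert-butyldimethylsilyl)oxy]propan-1-ol
Conditions: NaH (1.0 equiv), THF, 0 °C to rt; TBSCl (1.0 equiv)
Reagents that add atoms: tert-butyldimethylsilyl chloride, CC(C)(C)[Si](C)(C)Cl
Why: O-silylation of the sparingly soluble monosodium alkoxide (Williamson-type) should stop at the mono-silyl ether.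

Step 2
Reactants: 2 3-[(tert-butyldimethylsilyl)oxy]propan-1-ol
Product: 3 3-[(tert-butyldimethylsilyl)oxy]propanal
Conditions: TEMPO (10 mol%), PhI(OAc)2 (1.1 equiv), CH2Cl2, rt
Reagents that add atoms: none
Why: TEMPO/PhI(OAc)2 oxidation (oxoammonium mechanism) takes the primary alcohol to the aldehyde without over-oxidation and leaves the silyl ether intact.

Step 3
Reactants: 3 3-[(tert-butyldimethylsilyl)oxy]propanal
Product: 4 (E)-5-[(tert-butyldimethylsilyl)oxy]-2-methylpent-2-enal
Conditions: Ph3P=C(CH3)CHO (1.2 equiv), toluene, 80 °C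
Reagents that add atoms: 2-(triphenylphosphoranylidene)propanal, CC(C=O)=P(c1ccccc1)(c1ccccc1)c1ccccc1
Why: Wittig olefination with a formyl-stabilised ylide is under thermodynamic control and should give the trisubstituted (E)-enal, which fixes the E geometry of the diene.

Step 4
Reactants: 4 (E)-5-[(tert-butyldimethylsilyl)oxy]-2-methylpent-2-enal
Product: 5 (E)-tert-butyldimethyl[(4-methylhexa-3,5-dien-1-yl)oxy]silane
Conditions: Ph3PCH3Br, n-BuLi, THF, −78 to 0 °C
Reagents that add atoms: methyltriphenylphosphonium bromide, C[P+](c1ccccc1)(c1ccccc1)c1ccccc1.[Br-]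
Why: Wittig methylenation of the enal carbonyl installs the terminal vinyl group (the later C1=C2 unit) without touching the trisubstituted alkene.

Step 5
Reactants: 5 (E)-tert-butyldimethyl[(4-methylhexa-3,5-dien-1-yl)oxy]silane, 6 methacrolein
Product: 7 (1S,2R)-2-{2-[(tert-butyldimethylsilyl)oxy]ethyl}-1,3-dimethylcyclohex-3-ene-1-carbaldehyde
Conditions: 6 (3 equiv), (S)-o-tolyl-oxazaborolidine [from (S)-α,α-diphenylprolinol and tri(o-tolyl)boroxine] activated with HNTf2 (20 mol%), CH2Cl2, −78 °C; Et3N quench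
Reagents that add atoms: none
Why: Coordination of the formyl oxygen to the cationic boron lowers the LUMO of methacrolein, and the diene adds in a concerted, asynchronous [4+2] event in which the unsubstituted terminus C2 bonds first to the enal β-carbon C3 and C5 then bonds to C4; the closest known reaction type is the oxazaborolidinium-catalysed Diels–Alder reaction of 2-methylacrolein with acyclic 1,3-dienes. Ring A closes in this one intermolecular [4+2] cycloaddition as a cyclohexene that keeps the C1=C10 alkene. C4 is set by the catalyst, whose near phenyl group covers one face of the bound s-trans enal so that the diene should meet the Cα-Re face; C5 follows from the E geometry of the diene and the endo position of the formyl group, which puts C19 cis to C6. The step needs ortho regiochemistry, endo selectivity and face selectivity: the alkyl group on the diene terminus C5 and the preference for first bonding at the unhindered CH2 terminus should secure the first, the Lewis-acid-bound formyl group (with no bridge repulsion of the kind that sends 2-substituted acroleins exo with cyclic dienes) the second, and the chiral boron catalyst the third.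

Step 6
Reactants: 7 (1S,2R)-2-{2-[(tert-butyldimethylsilyl)oxy]ethyl}-1,3-dimethylcyclohex-3-ene-1-carbaldehyde
Product: 8 2-[(1S,2R)-2-{2-[(tert-butyldimethylsilyl)oxy]ethyl}-1,3-dimethylcyclohex-3-en-1-yl]-1,3-dioxolane
Conditions: (Me3SiOCH2)2 (1.5 equiv), Me3SiOTf (5 mol%), CH2Cl2, −78 to −20 °C; pyridine
Reagents that add atoms: 1,2-bis(trimethylsilyloxy)ethane, C[Si](C)(C)OCCO[Si](C)(C)C
Why: Acetalisation with the bis-silyl ether of ethylene glycol is driven by Si–O–Si formation and should mask the non-enolisable C19 aldehyde at low temperature without harming the silyl ether or the alkene.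

Step 7
Reactants: 8 2-[(1S,2R)-2-{2-[(tert-butyldimethylsilyl)oxy]ethyl}-1,3-dimethylcyclohex-3-en-1-yl]-1,3-dioxolane
Product: 9 (4R,5S)-4-{2-[(tert-butyldimethylsilyl)oxy]ethyl}-5-(1,3-dioxolan-2-yl)-3,5-dimethylcyclohex-2-en-1-one
Conditions: CrO3 (15 equiv), 3,5-dimethylpyrazole (15 equiv), CH2Cl2, −20 °C
Reagents that add atoms: chromium trioxide, O=[Cr](=O)=O
Why: Allylic oxidation with the CrO3·3,5-dimethylpyrazole complex should attack the secondary allylic C2 methylene beside vinylic C1–H (as at C7 of 5-ene steroids), because the other ring allylic site, C5–H, is tertiary and shielded by quaternary C4.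

Step 8
Reactants: 9 (4R,5S)-4-{2-[(tert-butyldimethylsilyl)oxy]ethyl}-5-(1,3-dioxolan-2-yl)-3,5-dimethylcyclohex-2-en-1-one
Product: 10 (1S,4R,5S)-4-{2-[(tert-butyldimethylsilyl)oxy]ethyl}-5-(1,3-dioxolan-2-yl)-3,5-dimethylcyclohex-2-en-1-ol
Conditions: (R)-2-methyl-CBS-oxazaborolidine (20 mol%), catecholborane (1.5 equiv), toluene, −78 °C; MeOH
Reagents that add atoms: none
Why: CBS reduction is 1,2-selective for enones; with the alkenyl side as the large group the (R)-catalyst should deliver hydride to the β face, which is also the face away from the pseudoaxial C4 α-methyl, so the new C2 carbinol centre should form as the 2α-alcohol.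

Step 9
Reactants: 11 (S)-citronellol
Product: 12 ({[(3S)-3,7-dimethyloct-6-en-1-yl]oxy}methyl)benzene
Conditions: NaH, BnBr, Bu4NI (cat.), THF, 0 °C to rt
Reagents that add atoms: benzyl bromide, BrCc1ccccc1
Why: Williamson etherification protects the future C15 oxygen; the C13 stereocentre is remote and untouched.

Step 10
Reactants: 12 ({[(3S)-3,7-dimethyloct-6-en-1-yl]oxy}methyl)benzene
Product: 13 (4S)-6-(benzyloxy)-4-methylhexanal
Conditions: O3, CH2Cl2, −78 °C; Me2S, −78 °C to rt
Reagents that add atoms: ozone, [O-][O+]=O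
Why: Ozonolysis with reductive work-up cleaves the trisubstituted alkene to the aldehyde whose carbonyl carbon becomes C9.

Step 11
Reactants: 13 (4S)-6-(benzyloxy)-4-methylhexanal
Product: 14 ({[(3S)-3-methylhept-6-en-1-yl]oxy}methyl)benzene
Conditions: Ph3PCH3Br, n-BuLi, THF, 0 °C
Reagents that add atoms: methyltriphenylphosphonium bromide, C[P+](c1ccccc1)(c1ccccc1)c1ccccc1.[Br-]
Why: Wittig methylenation adds the one carbon that becomes C8, which the six-carbon citronellol fragment lacks.

Step 12
Reactants: 14 ({[(3S)-3-methylhept-6-en-1-yl]oxy}methyl)benzene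
Product: 15 (5S)-7-(benzyloxy)-5-methylheptan-1-ol
Conditions: 9-BBN, THF, 0 °C to rt; NaOH, H2O2, 0 °C
Reagents that add atoms: hydrogen peroxide, OO
Why: Hydroboration–oxidation with 9-BBN is anti-Markovnikov on the terminal alkene and gives the primary alcohol.

Step 13
Reactants: 15 (5S)-7-(benzyloxy)-5-methylheptan-1-ol
Product: 16 (5S)-7-(benzyloxy)-5-methylheptanoic acid
Conditions: TEMPO (20 mol%), PhI(OAc)2 (2.2 equiv), MeCN/H2O 1:1, rt
Reagents that add atoms: water, O
Why: TEMPO/PhI(OAc)2 oxidation in aqueous acetonitrile takes the primary alcohol through the aldehyde hydrate to the acid and spares the benzyl ether.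

Step 14
Reactants: 10 (1S,4R,5S)-4-{2-[(tert-butyldimethylsilyl)oxy]ethyl}-5-(1,3-dioxolan-2-yl)-3,5-dimethylcyclohex-2-en-1-ol, 16 (5S)-7-(benzyloxy)-5-methylheptanoic acid
Product: 17 (1S,4R,5S)-4-{2-[(tert-butyldimethylsilyl)oxy]ethyl}-5-(1,3-dioxolan-2-yl)-3,5-dimethylcyclohex-2-en-1-yl (5S)-7-(benzyloxy)-5-methylheptanoate
Conditions: DCC (1.2 equiv), DMAP (0.2 equiv), CH2Cl2, 0 °C to rt
Reagents that add atoms: none
Why: Steglich esterification acylates the allylic alcohol with retention at C2, since the C2–O bond is not broken.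

Step 15
Reactants: 17 (1S,4R,5S)-4-{2-[(tert-butyldimethylsilyl)oxy]ethyl}-5-(1,3-dioxolan-2-yl)-3,5-dimethylcyclohex-2-en-1-yl (5S)-7-(benzyloxy)-5-methylheptanoate
Product: 20 seco acid with C9 attached to C10 (C9 epimers), via silyl ketene acetal 18 (not isolated), via trimethylsilyl ester 19 (not isolated)
Conditions: LiN(i-Pr)2 (1.5 equiv), Me3SiCl/Et3N, THF, −78 °C; rt, then 60 °C; H2O, aq. citric acid (pH 4)
Reagents that add atoms: none
Why: Ireland–Claisen rearrangement: the silyl ketene acetal should undergo a suprafacial [3,3] shift that moves the 2α C–O bond into a C9–C10 bond on the α face, so quaternary C10 is set by 1,3-chirality transfer (C20 β, C9 trans to C6), while C9 is not controlled here and is corrected in step 21.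

Step 16
Reactants: 20 seco acid (C9 epimers)
Product: 22 N-methoxy-N-methylamide of 20, via acid chloride 21 (not isolated)
Conditions: 1-chloro-N,N,2-trimethylprop-1-en-1-amine (1.2 equiv), CH2Cl2, 0 °C; MeNHOMe·HCl (1.5 equiv), pyridine, 0 °C to rt
Reagents that add atoms: N,O-dimethylhydroxylamine hydrochloride, CNOC.Cl
Why: Neutral conversion of the hindered C8 acid to its chloride, then amidation, gives the acylating group for ring closure without loss of the silyl ether or the acetal.

Step 17
Reactants: 22 N-methoxy-N-methylamide of 20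
Product: 23 C7 alcohol
Conditions: Bu4NF (1.2 equiv), THF, 0 °C to rt
Reagents that add atoms: none
Why: Fluoride desilylation frees the primary C7 hydroxyl; the benzyl ether, dioxolane and amide are inert.

Step 18
Reactants: 23 C7 alcohol
Product: 24 C7 iodide
Conditions: I2 (1.3 equiv), PPh3 (1.3 equiv), imidazole (2 equiv), CH2Cl2, 0 °C
Reagents that add atoms: iodine, II
Why: Appel-type iodination converts the unhindered primary alcohol to the iodide under buffered conditions.

Step 19
Reactants: 24 C7 iodide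
Product: 27 bicyclic 8-ketone (C9 epimers), via alkyllithium 25 (not isolated), via lithium hemiaminal alkoxide 26 (not isolated)
Conditions: t-BuLi (2.1 equiv), Et2O/pentane, −78 to −20 °C; H2O
Reagents that add atoms: none
Why: Iodine–lithium exchange is faster than addition to the amide, and the primary alkyllithium should then attack the N-methoxy-N-methylamide in a 6-exo-trig acyl substitution (Weinreb ketone synthesis) whose chelated tetrahedral intermediate releases the C8 ketone only on work-up; the trans ring fusion is already fixed by C5 and C10.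

Step 20
Reactants: 27 bicyclic 8-ketone (C9 epimers)
Product: 28 saturated 15-hydroxy 8-ketone (C9 epimers)
Conditions: H2 (1 atm), Pd/C (10 wt%), EtOH, rt
Reagents that add atoms: none
Why: Catalytic hydrogenation saturates the cis-disubstituted C1=C2 alkene (no new stereocentre) and hydrogenolyses the benzyl ether in the same operation.

Step 21
Reactants: 28 saturated 15-hydroxy 8-ketone (C9 epimers)
Product: 29 19,19-(ethylenedioxy)-15-hydroxy-17-norlabdan-8-one (9α-H)
Conditions: NaOMe (0.3 equiv), MeOH, 40 °C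
Reagents that add atoms: none
Why: Base-mediated epimerisation through the C8 enolate should set C9 under thermodynamic control, with the C11 chain equatorial (β) on the chair of ring B and free of the syn-axial contacts with H-5 and H-7 that the 9-epimer suffers.

Step 22
Reactants: 29 19,19-(ethylenedioxy)-15-hydroxy-17-norlabdan-8-one
Product: 30 19,19-(ethylenedioxy)labd-8(17)-en-15-ol
Conditions: Ph3PCH3Br (5 equiv), KOtBu (4.5 equiv), toluene, 80 °C
Reagents that add atoms: methyltriphenylphosphonium bromide, C[P+](c1ccccc1)(c1ccccc1)c1ccccc1.[Br-]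
Why: Wittig methylenation of the hindered 8-ketone with excess ylide installs C17 as the exocyclic methylene; C9 already holds its stable configuration, so enolisation cannot scramble it.

Step 23
Reactants: 30 19,19-(ethylenedioxy)labd-8(17)-en-15-ol
Product: 31 19,19-(ethylenedioxy)labd-8(17)-en-15-yl octadecanoate
Conditions: C17H35COCl (1.2 equiv), pyridine, DMAP (cat.), CH2Cl2, 0 °C to rt
Reagents that add atoms: octadecanoyl chloride, CCCCCCCCCCCCCCCCCC(=O)Cl
Why: Acylation of the only free hydroxyl (primary C15–OH) with the acid chloride gives the stearate.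

Step 24
Reactants: 31 19,19-(ethylenedioxy)labd-8(17)-en-15-yl octadecanoate
Product: 32 19-oxolabd-8(17)-en-15-yl octadecanoate
Conditions: AcOH/H2O/THF (3:1:1), 45 °C
Reagents that add atoms: water, O
Why: Mild aqueous-acid hydrolysis of the dioxolane releases the C19 aldehyde; the acid is too weak to protonate the 1,1-disubstituted alkene or cleave the ester.

Step 25
Reactants: 32 19-oxolabd-8(17)-en-15-yl octadecanoate
Product: 33 15-(octadecanoyloxy)labd-8(17)-en-19-oic acid (CNP0298278.1)
Conditions: NaClO2, NaH2PO4, 2-methylbut-2-ene, t-BuOH/THF/H2O, 0 °C to rt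
Reagents that add atoms: sodium chlorite, [Na+].[O-]Cl=O
Why: Pinnick oxidation converts the hindered, non-enolisable aldehyde to the acid, while the scavenger removes hypochlorite so that the exocyclic alkene and the stearate are untouched.

**Compound list**

1 | propane-1,3-diol | OCCCO | starting material
2 | 3-[(tert-butyldimethylsilyl)oxy]propan-1-ol | CC(C)(C)[Si](C)(C)OCCCO | intermediate
3 | 3-[(tert-butyldimethylsilyl)oxy]propanal | CC(C)(C)[Si](C)(C)OCCC=O | intermediate
4 | (E)-5-[(tert-butyldimethylsilyl)oxy]-2-methylpent-2-enal | CC(C)(C)[Si](C)(C)OCC/C=C(\C)C=O | intermediate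
5 | (E)-tert-butyldimethyl[(4-methylhexa-3,5-dien-1-yl)oxy]silane | C=C/C(C)=C/CCO[Si](C)(C)C(C)(C)C | intermediate
6 | methacrolein (2-methylprop-2-enal) | CC(=C)C=O | starting material
7 | (1S,2R)-2-{2-[(tert-butyldimethylsilyl)oxy]ethyl}-1,3-dimethylcyclohex-3-ene-1-carbaldehyde, formyl cis to the side arm | CC(C)(C)[Si](C)(C)OCC[C@@H]1C(C)=CCC[C@]1(C)C=O | intermediate
8 | 2-[(1S,2R)-2-{2-[(tert-butyldimethylsilyl)oxy]ethyl}-1,3-dimethylcyclohex-3-en-1-yl]-1,3-dioxolane | CC(C)(C)[Si](C)(C)OCC[C@@H]1C(C)=CCC[C@]1(C)C2OCCO2 | intermediate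
9 | (4R,5S)-4-{2-[(tert-butyldimethylsilyl)oxy]ethyl}-5-(1,3-dioxolan-2-yl)-3,5-dimethylcyclohex-2-en-1-one (C2 enone) | CC(C)(C)[Si](C)(C)OCC[C@@H]1C(C)=CC(=O)C[C@]1(C)C2OCCO2 | intermediate
10 | (1S,4R,5S)-4-{2-[(tert-butyldimethylsilyl)oxy]ethyl}-5-(1,3-dioxolan-2-yl)-3,5-dimethylcyclohex-2-en-1-ol (2α-OH, trans to the arm and to the dioxolanyl group) | CC(C)(C)[Si](C)(C)OCC[C@@H]1C(C)=C[C@@H](O)C[C@]1(C)C2OCCO2 | intermediate
11 | (S)-citronellol | CC(C)=CCC[C@H](C)CCO | starting material
12 | ({[(3S)-3,7-dimethyloct-6-en-1-yl]oxy}methyl)benzene | CC(C)=CCC[C@H](C)CCOCc1ccccc1 | intermediate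
13 | (4S)-6-(benzyloxy)-4-methylhexanal | O=CCC[C@H](C)CCOCc1ccccc1 | intermediate
14 | ({[(3S)-3-methylhept-6-en-1-yl]oxy}methyl)benzene | C=CCC[C@H](C)CCOCc1ccccc1 | intermediate
15 | (5S)-7-(benzyloxy)-5-methylheptan-1-ol | OCCCC[C@H](C)CCOCc1ccccc1 | intermediate
16 | (5S)-7-(benzyloxy)-5-methylheptanoic acid | OC(=O)CCC[C@H](C)CCOCc1ccccc1 | intermediate
17 | (1S,4R,5S)-4-{2-[(tert-butyldimethylsilyl)oxy]ethyl}-5-(1,3-dioxolan-2-yl)-3,5-dimethylcyclohex-2-en-1-yl (5S)-7-(benzyloxy)-5-methylheptanoate | CC(C)(C)[Si](C)(C)OCC[C@@H]1C(C)=C[C@@H](OC(=O)CCC[C@H](C)CCOCc2ccccc2)C[C@]1(C)C3OCCO3 | intermediate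
18 | trimethylsilyl ketene acetal of 17 (enol ether geometry not defined) | CC(C)(C)[Si](C)(C)OCC[C@@H]1C(C)=C[C@@H](OC(O[Si](C)(C)C)=CCC[C@H](C)CCOCc2ccccc2)C[C@]1(C)C3OCCO3 | intermediate
19 | trimethylsilyl ester of 20 (C9 epimers) | C[Si](C)(C)OC(=O)C(CC[C@H](C)CCOCc1ccccc1)[C@@]2(C)C=CC[C@](C)(C3OCCO3)[C@@H]2CCO[Si](C)(C)C(C)(C)C | intermediate
20 | (5S)-7-(benzyloxy)-2-[(1S,5S,6R)-6-{2-[(tert-butyldimethylsilyl)oxy]ethyl}-5-(1,3-dioxolan-2-yl)-1,5-dimethylcyclohex-2-en-1-yl]-5-methylheptanoic acid, both epimers at C2 of the acid (labdane C9) | OC(=O)C(CC[C@H](C)CCOCc1ccccc1)[C@@]2(C)C=CC[C@](C)(C3OCCO3)[C@@H]2CCO[Si](C)(C)C(C)(C)C | intermediate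
21 | acid chloride of 20 | ClC(=O)C(CC[C@H](C)CCOCc1ccccc1)[C@@]2(C)C=CC[C@](C)(C3OCCO3)[C@@H]2CCO[Si](C)(C)C(C)(C)C | intermediate
22 | N-methoxy-N-methylamide of 20 | CON(C)C(=O)C(CC[C@H](C)CCOCc1ccccc1)[C@@]2(C)C=CC[C@](C)(C3OCCO3)[C@@H]2CCO[Si](C)(C)C(C)(C)C | intermediate
23 | amide 22 with the silyl ether replaced by a free C7 hydroxyl (2-hydroxyethyl arm) | CON(C)C(=O)C(CC[C@H](C)CCOCc1ccccc1)[C@@]2(C)C=CC[C@](C)(C3OCCO3)[C@@H]2CCO | intermediate
24 | amide 23 with the C7 hydroxyl replaced by iodine (2-iodoethyl arm) | CON(C)C(=O)C(CC[C@H](C)CCOCc1ccccc1)[C@@]2(C)C=CC[C@](C)(C3OCCO3)[C@@H]2CCI | intermediate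
25 | C7 alkyllithium from 24 | CON(C)C(=O)C(CC[C@H](C)CCOCc1ccccc1)[C@@]2(C)C=CC[C@](C)(C3OCCO3)[C@@H]2CC[Li] | intermediate
26 | lithium alkoxide of the cyclic C8 N-methoxy-N-methyl hemiaminal (ring B closed) | CON(C)C1(O[Li])CC[C@@H]2[C@](C)(C=CC[C@]2(C)C3OCCO3)C1CC[C@H](C)CCOCc4ccccc4 | intermediate
27 | 15-(benzyloxy)-19,19-(ethylenedioxy)-17-norlabd-1-en-8-one, C9 epimers | O=C1CC[C@@H]2[C@](C)(C=CC[C@]2(C)C3OCCO3)C1CC[C@H](C)CCOCc4ccccc4 | intermediate
28 | 19,19-(ethylenedioxy)-15-hydroxy-17-norlabdan-8-one, C9 epimers | O=C1CC[C@@H]2[C@](C)(CCC[C@]2(C)C3OCCO3)C1CC[C@H](C)CCO | intermediate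
29 | 19,19-(ethylenedioxy)-15-hydroxy-17-norlabdan-8-one, 9α-H (C11 chain β, equatorial) | O=C1CC[C@@H]2[C@](C)(CCC[C@]2(C)C3OCCO3)[C@H]1CC[C@H](C)CCO | intermediate
30 | 19,19-(ethylenedioxy)labd-8(17)-en-15-ol | C=C1CC[C@@H]2[C@](C)(CCC[C@]2(C)C3OCCO3)[C@H]1CC[C@H](C)CCO | intermediate
31 | 19,19-(ethylenedioxy)labd-8(17)-en-15-yl octadecanoate | C=C1CC[C@@H]2[C@](C)(CCC[C@]2(C)C3OCCO3)[C@H]1CC[C@H](C)CCOC(=O)CCCCCCCCCCCCCCCCC | intermediate
32 | 19-oxolabd-8(17)-en-15-yl octadecanoate | C=C1CC[C@@H]2[C@](C)(CCC[C@]2(C)C=O)[C@H]1CC[C@H](C)CCOC(=O)CCCCCCCCCCCCCCCCC | intermediate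
33 | 15-(octadecanoyloxy)labd-8(17)-en-19-oic acid (CNP0298278.1) | C=C1CC[C@@H]2[C@](C)(CCC[C@]2(C)C(=O)O)[C@H]1CC[C@H](C)CCOC(=O)CCCCCCCCCCCCCCCCC | target

**Step count**

Total: 25 steps. Longest linear sequence: 20 steps (steps 1–8 and 14–25); the side-chain acid 16 takes 5 steps (9–13).

**Steps most likely to fail, with fallbacks**

1. Step 5. The inner methyl of the diene may draw the enal β-carbon to C5 (loss of ortho regiocontrol), or exo approach may compete, either of which erodes the C4/C5 pair. The fallback sets out from 3 and 6 and returns at 8, polarising the diene with an oxygen on C1. Aldehyde 3 would be condensed with 3-(triphenylphosphoranylidene)butan-2-one to (E)-6-[(tert-butyldimethylsilyl)oxy]-3-methylhex-3-en-2-one F1. Enolisation towards the methyl group (i-Pr3SiOTf, Et3N) would give the 2-silyloxy diene F2. Cycloaddition with 6 under the same boron catalyst should give the silyl enol ether aldehyde F3, in which the formyl-bearing carbon is para to the silyloxy carbon and therefore bonded to C5. Acetalisation as in step 6 would give the dioxolane F4, CsF/PhNTf2 the enol triflate F5, and reduction of the triflate (Pd(OAc)2, PPh3, HCO2H, Bu3N, DMF) would rejoin the route at 8.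

2. Step 15. The [3,3] shift may stall because the new bond to C10 must form on the α face syn to the C4 α-methyl, which leaves time for hydrolysis or C-silylation of the ketene acetal. The fallback sets out from 9 and 16 and returns at 20 (steps 8 and 14 are then not needed), replacing the sigmatropic shift by a conjugate addition. Acid 16 would be converted to the methyl ester F6 (MeI, K2CO3) and then to the trimethylsilyl ketene acetal F7 (LiN(i-Pr)2, Me3SiCl). Fluoride-catalysed Mukaiyama–Michael addition of F7 to enone 9 [tris(dimethylamino)sulfonium difluorotrimethylsilicate (cat.), THF], anti to the C5 arm, should give the silyl enol ether adduct F8 with C9 on the α face of C10. CsF/PhNTf2 would give the enol triflate F9, formate reduction under Pd(OAc)2/PPh3 the alkene methyl ester F10, and LiOH hydrolysis would return the route to 20.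

3. Step 19. Intramolecular proton transfer from C9–H to the alkyllithium, or intermolecular attack, may outrun the 6-exo acylation. The fallback sets out from 24 and returns at 27, using a stabilised carbanion. Iodide 24 would be displaced with PhSO2Na (DMF) to give the sulfone F11. LiN(SiMe3)2 (2.2 equiv, THF, −78 to 0 °C) would form the α-sulfonyl carbanion at C7, which should be acylated by the N-methoxy-N-methylamide to the cyclic β-keto sulfone F12. Reductive desulfonylation with SmI2 (THF/MeOH, −78 °C) would give 27.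

**Further compounds**

F1 | step 5 | (E)-6-[(tert-butyldimethylsilyl)oxy]-3-methylhex-3-en-2-one | CC(=O)/C(C)=C/CCO[Si](C)(C)C(C)(C)C
F2 | step 5 | (E)-tert-butyldimethyl({4-methyl-5-[(triisopropylsilyl)oxy]hexa-3,5-dien-1-yl}oxy)silane | C=C(O[Si](C(C)C)(C(C)C)C(C)C)/C(C)=C/CCO[Si](C)(C)C(C)(C)C
F3 | step 5 | (1S,2R)-2-{2-[(tert-butyldimethylsilyl)oxy]ethyl}-1,3-dimethyl-4-[(triisopropylsilyl)oxy]cyclohex-3-ene-1-carbaldehyde | CC(C)(C)[Si](C)(C)OCC[C@@H]1C(C)=C(O[Si](C(C)C)(C(C)C)C(C)C)CC[C@]1(C)C=O
F4 | step 5 | 1,3-dioxolane of F3 | CC(C)(C)[Si](C)(C)OCC[C@@H]1C(C)=C(O[Si](C(C)C)(C(C)C)C(C)C)CC[C@]1(C)C2OCCO2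
F5 | step 5 | C1 enol triflate corresponding to F4 | CC(C)(C)[Si](C)(C)OCC[C@@H]1C(C)=C(OS(=O)(=O)C(F)(F)F)CC[C@]1(C)C2OCCO2
F6 | step 15 | methyl (5S)-7-(benzyloxy)-5-methylheptanoate | COC(=O)CCC[C@H](C)CCOCc1ccccc1
F7 | step 15 | trimethylsilyl ketene acetal of F6 (geometry not defined) | COC(O[Si](C)(C)C)=CCC[C@H](C)CCOCc1ccccc1
F8 | step 15 | Michael adduct as the C2 trimethylsilyl enol ether, methyl ester (C9 epimers) | COC(=O)C(CC[C@H](C)CCOCc1ccccc1)[C@@]2(C)C=C(O[Si](C)(C)C)C[C@](C)(C3OCCO3)[C@@H]2CCO[Si](C)(C)C(C)(C)C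
F9 | step 15 | C2 enol triflate corresponding to F8 | COC(=O)C(CC[C@H](C)CCOCc1ccccc1)[C@@]2(C)C=C(OS(=O)(=O)C(F)(F)F)C[C@](C)(C3OCCO3)[C@@H]2CCO[Si](C)(C)C(C)(C)C
F10 | step 15 | methyl ester of 20 | COC(=O)C(CC[C@H](C)CCOCc1ccccc1)[C@@]2(C)C=CC[C@](C)(C3OCCO3)[C@@H]2CCO[Si](C)(C)C(C)(C)C
F11 | step 19 | C7 phenyl sulfone corresponding to 24 | CON(C)C(=O)C(CC[C@H](C)CCOCc1ccccc1)[C@@]2(C)C=CC[C@](C)(C3OCCO3)[C@@H]2CCS(=O)(=O)c4ccccc4
F12 | step 19 | 7-(phenylsulfonyl) derivative of 27 (cyclic β-keto sulfone) | O=C1C(S(=O)(=O)c5ccccc5)C[C@@H]2[C@](C)(C=CC[C@]2(C)C3OCCO3)C1CC[C@H](C)CCOCc4ccccc4
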